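The numbers in the tables come from a simulation with constants of no real substance, and the scatter is random.

**Easy step.** I began with what each flask had to do by 20 min, then set the earlier runs beside it and asked what each feed would cost.

| setting | Sunday's | Wednesday's | Thursday's | spring | midnight | autumn | summer |
|---|---|---|---|---|---|---|---|
| substrate | 0.10 M | 0.050 M | 0.075 M | 0.10 M (fed, over 4.0 min) | 0.10 M | 0.10 M | 0.10 M |
| coupling partner | 0.18 M | 0.18 M | 0.18 M | 0.180 M | 0.180 M | 0.180 M (fed, over 1.0 min) | 0.180 M (fed, over 4.0 min) |
| free catalyst | 0.50 mM | 0.50 mM | 0.50 mM | 0.50 mM | 0.50 mM | 0.50 mM | 0.50 mM |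
| remark | run made earlier | run made earlier | run made earlier | all else is in the flask from the start; the feed brings no volume worth counting | everything together at the start | all else is in the flask from the start; the feed brings no volume worth counting | all else is in the flask from the start; the feed brings no volume worth counting |
| time |  |  |  | 20 min | 20 min | 20 min | 20 min |

| run | time / min | product / % | substrate / % |
|---|---|---|---|
| Sunday's | 1.00 | 8 | 93 |
| Sunday's | 1.50 | 9 | 91 |
| Sunday's | 2.50 | 14 | 86 |
| Sunday's | 4.00 | 22 | 81 |
| Sunday's | 8.00 | 29 | 68 |
| Sunday's | 12.0 | 39 | 59 |
| Wednesday's | 0.833 | 12 | 89 |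
| Wednesday's | 2.50 | 26 | 75 |
| Wednesday's | 4.00 | 34 | 65 |
| Wednesday's | 6.00 | 47 | 52 |
| Wednesday's | 10.0 | 65 | 35 |
| Wednesday's | 12.0 | 69 | 29 |
| Thursday's | 2.00 | 15 | 84 |
| Thursday's | 4.00 | 26 | 74 |
| Thursday's | 6.00 | 31 | 66 |
| Thursday's | 8.00 | 42 | 58 |
| Thursday's | 10.0 | 44 | 51 |
| Thursday's | 12.0 | 51 | 47 |

(scatter of a reading: 1.5 percentage points)

- which flask leads in amount of product, in percent of the substrate charged ("all alike" within 1.5 percentage points) (spring / midnight / autumn / summer / all alike)
- how much product is there at the end, in percent of the substrate charged: spring
- how much product is there at the end, in percent of the substrate charged: midnight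
- how much product is there at the end, in percent of the substrate charged: autumn
- how much product is there at the end, in percent of the substrate charged: summer

- the numbers in the tables scatter with a standard deviation of 1.5 percentage points

**Start slope.** Sunday's run has midnight's charges, so it draws midnight's curve. Over its first 4.00 min the readings gave product at 0.00550 M min⁻¹. By that time Wednesday's run, with half the substrate, had made 0.0170 M against Sunday's 0.0220 M. So c(substrate) steered the rate weakly, and I expected a slow substrate feed to cost little.

**Knee and crossing.** From there to 12.0 min the readings put Sunday's slope at 0.00213 M min⁻¹, which is less than the start slope. Held at that slope, product would cross substrate at the half mark near 17.2 min and reach 56.0 % at 20 min. The slope had fallen once, so I expected it to go on falling and placed midnight below that mark.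

**Lag rule.** A steady feed delivers its charge late by half the feed time on average, like a ramp against a step. I assumed that the rate follows c(coupling partner), whose charge never varied in the runs, and that the slowing runs by the clock. The missed minutes are then early ones, priced at the start slope. For summer, that slope times half of 4.0 min, over the substrate charge, gives 11 points, which I call the lag cost. I expected summer to end that far behind midnight.

**Result.** The forecast chose midnight at 54 %, with spring 53 %, autumn 53.5 % and summer 51.5 %, the partner feed “costing 1–3 points”, so my summer gap was wider. The flasks gave midnight 52.1 %, autumn 50.0 %, spring 49.2 % and summer 44.3 %.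

    substrate + coupling partner + free catalyst → product + free catalyst, rate k1*[substrate]*[coupling partner]*[free catalyst]/(1 + ([substrate]/sat1)) (10.7 mM, k = 7760 M⁻² min⁻¹)
    2 free catalyst → spent catalyst (k = 141 M⁻¹ min⁻¹)

**Lag cost.** Summer ended 7.8 points behind midnight, which is 0.709 of my lag cost. Autumn, fed over 1.0 min, carries a lag cost of 2.8 points and ended 2.1 points behind, which is 0.766 of it. The largest single effect on summer's gap at 20 min is the term in c(substrate) in the denominator of the rate, and at that time summer held 55.7 % of its substrate against midnight's 47.9 %. With that term taken away, the gap between midnight and summer falls from 7.8 points to 1.9 points.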